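The route cuts the C2=C3 bond in the pyrrole half of the 6-bromoindole (ring B). Because C3 carries imidazole C5 and C2 is an unsubstituted CH next to N1, C3 is traced back to a heteroaryl aryl ketone carbon and C2 to the formyl carbon of a formamide on C7a. One titanium-mediated reductive coupling joins these two carbonyl carbons, closes the five-membered ring and delivers the aromatic indole with bromine already fixed at C6. The precursor is the bis-SEM 2-(indol-3-yl)imidazol-5-yl 2-formamido-4-bromophenyl ketone, assembled by C5 lithiation of the protected 2-(indol-3-yl)imidazole, acylation with a Weinreb amide and N-formylation.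

Key step: step 6

Remark: SEM = 2-(trimethylsilyl)ethoxymethyl (CH2OCH2CH2SiMe3); ring A is the unbrominated indole, ring B the 6-bromoindole, ring C the imidazole. Once ring C is unprotected its two N–H tautomers are one compound, so the 2,5-disubstituted imidazole made here is the target.

Step 1
Reactants: 1 indole-3-carbaldehyde; 2 glyoxal; 3 ammonia
Product: 4 3-(1H-imidazol-2-yl)-1H-indole
Conditions: glyoxal (40% aq., 3 equiv), aq. NH3 (28%, excess), EtOH, 0 °C to rt
Reagents that add atoms: glyoxal O=CC=O; ammonia N
Why: In this Debus–Radziszewski imidazole synthesis the aldehyde carbon becomes imidazole C2 as it condenses with the glyoxal/ammonia diimine, and the indole N–H needs no protection under these mild aqueous conditions.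

Step 2
Reactants: 4 3-(1H-imidazol-2-yl)-1H-indole; 5 2-(trimethylsilyl)ethoxymethyl chloride (SEMCl)
Product: 7 1-SEM-3-(1-SEM-imidazol-2-yl)indole, via disodium salt 6 (not isolated)
Conditions: NaH (2.3 equiv), DMF, 0 °C; then SEMCl (2.2 equiv), 0 °C to rt
Reagents that add atoms: 2-(trimethylsilyl)ethoxymethyl chloride C[Si](C)(C)CCOCCl
Why: Double N-alkylation (SN2 at the chloromethyl ether) of the indolide/imidazolide dianion should be clean, and because the 2-substituted imidazole is symmetric either ring nitrogen gives the same product.

Step 3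
Reactants: 8 2-amino-4-bromobenzoic acid; 9 N,O-dimethylhydroxylamine hydrochloride
Product: 11 2-amino-4-bromo-N-methoxy-N-methylbenzamide, via benzotriazol-1-yl ester 10 (not isolated)
Conditions: MeNHOMe·HCl (1.3 equiv), EDC·HCl, HOBt, N-methylmorpholine, DMF, 0 °C to rt
Reagents that add atoms: N,O-dimethylhydroxylamine hydrochloride CNOC.Cl
Why: In this carbodiimide/HOBt amide coupling the aniline nitrogen, deactivated by conjugation with the ortho carboxyl group, should not compete with the far more nucleophilic hydroxylamine, so the Weinreb amide forms without N-protection.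

Step 4
Reactants: 7 1-SEM-3-(1-SEM-imidazol-2-yl)indole; 11 2-amino-4-bromo-N-methoxy-N-methylbenzamide
Product: 14 (2-amino-4-bromophenyl)[2-(1-SEM-indol-3-yl)-1-SEM-imidazol-5-yl]methanone, via 5-lithioimidazole 12 (not isolated), via dilithium tetrahedral adduct 13 (not isolated)
Conditions: 7 (2.3 equiv), n-BuLi (2.2 equiv), THF, −78 °C; then 11 (1.0 equiv), −78 to −20 °C; aq. NH4Cl
Reagents that add atoms: none
Why: Directed lithiation at imidazole C5 (the most acidic C–H, next to the SEM-bearing nitrogen, whereas indole C2–H of an N-SEM indole is metalated only at higher temperature) is followed by a Weinreb ketone synthesis in which one equivalent of 12 deprotonates the NH2 group, the second adds to the amide, the chelated adduct 13 (racemic) blocks over-addition, and the slight deficit of n-BuLi relative to 7 leaves no alkyllithium for bromine–lithium exchange.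

Step 5
Reactants: 14 (2-amino-4-bromophenyl)[2-(1-SEM-indol-3-yl)-1-SEM-imidazol-5-yl]methanone; 15 formic acid
Product: 16 N-{5-bromo-2-[2-(1-SEM-indol-3-yl)-1-SEM-imidazole-5-carbonyl]phenyl}formamide
Conditions: HCO2H, Ac2O, 55 °C (acetic formic anhydride made beforehand); then 14, THF, 0 °C to rt
Reagents that add atoms: acetic formic anhydride CC(=O)OC=O (made from formic acid O=CO and acetic anhydride)
Why: N-Formylation by a mixed anhydride should succeed even on this weakly nucleophilic ortho-acyl aniline, since acetic formic anhydride delivers its more electrophilic, less hindered formyl group and the SEM groups tolerate the weakly acidic medium.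

Step 6
Reactants: 16 N-{5-bromo-2-[2-(1-SEM-indol-3-yl)-1-SEM-imidazole-5-carbonyl]phenyl}formamide
Product: 18 6-bromo-3-[2-(1-SEM-indol-3-yl)-1-SEM-imidazol-5-yl]-1H-indole (bis-SEM nortopsentin C), via dichlorotitanium diolate 17 (not isolated)
Conditions: TiCl3 (4 equiv), Zn dust (8 equiv), THF, reflux; slow addition of 16 at high dilution; aq. Na2EDTA work-up
Reagents that add atoms: none
Why: Zinc reduces TiCl3 to a divalent titanium chloride that transfers two electrons to the electron-poor diaryl ketone, and the resulting titanium-bound ketyl carbon (future C3) adds to the neighbouring formyl carbon (future C2), joining two carbons of like electrophilic polarity in the tetravalent titanium diolate 17. A second equivalent of low-valent titanium strips both oxygens from 17, which installs C2=C3 and aromatises ring B. The closest known reaction type is the Fürstner indole synthesis, a McMurry-type intramolecular oxo-amide coupling with TiCl3/Zn. The ring closes in a 5-exo-trig mode, the ketyl carbon attacking the exocyclic formyl C=O. No stereocentre survives, since the two cis carbinol centres of 17 both become sp2. The step needs ring closure to outrun intermolecular pinacol coupling, over-reduction of the ketone and reduction of the C6–Br bond; the ortho placement of formamide and ketone, the much easier reduction of the ketone than of the aryl bromide, slow addition at high dilution and a short reflux are relied on.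

Step 7
Reactants: 18 6-bromo-3-[2-(1-SEM-indol-3-yl)-1-SEM-imidazol-5-yl]-1H-indole
Product: 19 nortopsentin C
Conditions: Bu4NF (1 M in THF, 8 equiv), ethylenediamine (6 equiv), DMF, 80 °C
Reagents that add atoms: none
Why: Fluoride-induced SEM cleavage (attack at silicon, loss of ethylene and formaldehyde, the latter trapped by ethylenediamine) should free both the ring A and ring C nitrogens, after which imidazole tautomerism makes the product identical with the target as drawn.

Compound list
1 | indole-3-carbaldehyde | O=Cc1c[nH]c2ccccc12 | starting material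
2 | glyoxal | O=CC=O | starting material
3 | ammonia | N | starting material
4 | 3-(1H-imidazol-2-yl)-1H-indole | c1ccc2c(c1)[nH]cc2-c1ncc[nH]1 | intermediate
5 | 2-(trimethylsilyl)ethoxymethyl chloride (SEMCl) | C[Si](C)(C)CCOCCl | starting material
6 | disodium salt of 4 (indolide/imidazolide dianion) | [Na+].[Na+].c1ccc2c(c1)[n-]cc2-c1ncc[n-]1 | intermediate (not isolated)
7 | 1-SEM-3-(1-SEM-imidazol-2-yl)indole | C[Si](C)(C)CCOCn1ccnc1-c1cn(COCC[Si](C)(C)C)c2ccccc12 | intermediate
8 | 2-amino-4-bromobenzoic acid | Nc1cc(Br)ccc1C(=O)O | starting material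
9 | N,O-dimethylhydroxylamine hydrochloride | CNOC.Cl | starting material
10 | benzotriazol-1-yl 2-amino-4-bromobenzoate | Nc1cc(Br)ccc1C(=O)On1nnc2ccccc12 | intermediate (not isolated)
11 | 2-amino-4-bromo-N-methoxy-N-methylbenzamide | CON(C)C(=O)c1ccc(Br)cc1N | intermediate
12 | 5-lithio derivative of 7 | [Li]c1cnc(-c2cn(COCC[Si](C)(C)C)c3ccccc23)n1COCC[Si](C)(C)C | intermediate (not isolated)
13 | dilithium tetrahedral adduct of 12 and the N-lithio anilide of 11 (racemic) | CON(C)C(O[Li])(c1ccc(Br)cc1N[Li])c1cnc(-c2cn(COCC[Si](C)(C)C)c3ccccc23)n1COCC[Si](C)(C)C | intermediate (not isolated)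
14 | (2-amino-4-bromophenyl)[2-(1-SEM-indol-3-yl)-1-SEM-imidazol-5-yl]methanone | Nc1cc(Br)ccc1C(=O)c1cnc(-c2cn(COCC[Si](C)(C)C)c3ccccc23)n1COCC[Si](C)(C)C | intermediate
15 | formic acid | O=CO | starting material
16 | N-{5-bromo-2-[2-(1-SEM-indol-3-yl)-1-SEM-imidazole-5-carbonyl]phenyl}formamide | O=CNc1cc(Br)ccc1C(=O)c1cnc(-c2cn(COCC[Si](C)(C)C)c3ccccc23)n1COCC[Si](C)(C)C | intermediate
17 | dichlorotitanium cis-2,3-diolate of 6-bromo-3-[2-(1-SEM-indol-3-yl)-1-SEM-imidazol-5-yl]indoline (tetravalent titanium; racemic, one enantiomer drawn) | Cl[Ti]1(Cl)O[C@H]2Nc3cc(Br)ccc3[C@]2(O1)c1cnc(-c2cn(COCC[Si](C)(C)C)c3ccccc23)n1COCC[Si](C)(C)C | intermediate (not isolated)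
18 | 6-bromo-3-[2-(1-SEM-indol-3-yl)-1-SEM-imidazol-5-yl]-1H-indole (bis-SEM nortopsentin C) | Brc1ccc2c(c[nH]c2c1)-c1cnc(-c2cn(COCC[Si](C)(C)C)c3ccccc23)n1COCC[Si](C)(C)C | intermediate
19 | nortopsentin C, 6-bromo-3-[2-(1H-indol-3-yl)-1H-imidazol-4-yl]-1H-indole | Brc1ccc2c(-c3c[nH]c(-c4c[nH]c5ccccc45)n3)c[nH]c2c1 | target

Total step count: 7
Longest linear sequence: 6 steps (steps 1, 2, 4, 5, 6, 7; step 3 is a one-step side branch)

Steps most likely to fail

Step 6. The reductive closure may lose material through cleavage of the C–Br bond, through intermolecular pinacol-type dimerisation of the ketone, or through SEM loss on long contact with the Lewis-acidic titanium and zinc chlorides. The fallback sets out from 14 and skips step 5, bringing in C2 by olefination instead. Wittig reaction of 14 with the ylide from (methoxymethyl)triphenylphosphonium chloride and KOt-Bu (excess, THF, 0 °C to rt) should give the enol ether 5-[1-(2-amino-4-bromophenyl)-2-methoxyethenyl]-2-(1-SEM-indol-3-yl)-1-SEM-imidazole F1 as an E/Z mixture, both isomers being usable. Brief acid treatment (TFA, CH2Cl2, 0 °C) should protonate the enol ether, let the ortho NH2 group close onto the oxocarbenium carbon and expel methanol, which comes back to the route at 18.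

Step 4. Metalation may occur at indole C2 of ring A in competition with imidazole C5, and the carbanion may be consumed by proton transfer or halogen–metal exchange before it acylates. The fallback sets out from 4. Selective mono-alkylation of the more acidic imidazole N–H (NaH 1.0 equiv, SEMCl 5 1.0 equiv, THF, 0 °C) should give 3-(1-SEM-imidazol-2-yl)-1H-indole F2. Two equivalents of n-BuLi (THF, −78 °C) then form the N,C5-dilithio species F3, in which the indolide anion shuts down metalation at indole C2. Addition of F3 to Weinreb amide 11 should give (2-amino-4-bromophenyl)[2-(1H-indol-3-yl)-1-SEM-imidazol-5-yl]methanone F4. Alkylation of the indole nitrogen, which is more acidic than the ketone-conjugated NH2 group (NaH 1.0 equiv, SEMCl 5, DMF, 0 °C), comes back to the route at 14.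

Step 1. Self-condensation of glyoxal with ammonia may outrun condensation with the poorly electrophilic, vinylogous-amide aldehyde. The fallback sets out from 1. Condensation with ethylenediamine (t-BuOH, rt) should give the aminal 3-(imidazolidin-2-yl)-1H-indole F5, which is oxidised in the same flask (I2, K2CO3, 70 °C) to 3-(4,5-dihydro-1H-imidazol-2-yl)-1H-indole F6. Dehydrogenation of F6 (activated MnO2, 1,4-dioxane, reflux) comes back to the route at 4.

Further compounds
F1 | step 6 | 5-[1-(2-amino-4-bromophenyl)-2-methoxyethenyl]-2-(1-SEM-indol-3-yl)-1-SEM-imidazole (E/Z mixture) | COC=C(c1ccc(Br)cc1N)c1cnc(-c2cn(COCC[Si](C)(C)C)c3ccccc23)n1COCC[Si](C)(C)C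
F2 | step 4 | 3-(1-SEM-imidazol-2-yl)-1H-indole | C[Si](C)(C)CCOCn1ccnc1-c1c[nH]c2ccccc12
F3 | step 4 | N,C5-dilithio derivative of F2 | [Li]c1cnc(-c2cn([Li])c3ccccc23)n1COCC[Si](C)(C)C
F4 | step 4 | (2-amino-4-bromophenyl)[2-(1H-indol-3-yl)-1-SEM-imidazol-5-yl]methanone | Nc1cc(Br)ccc1C(=O)c1cnc(-c2c[nH]c3ccccc23)n1COCC[Si](C)(C)C
F5 | step 1 | 3-(imidazolidin-2-yl)-1H-indole | c1ccc2c(c1)[nH]cc2C1NCCN1
F6 | step 1 | 3-(4,5-dihydro-1H-imidazol-2-yl)-1H-indole | c1ccc2c(c1)[nH]cc2C1=NCCN1
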